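Your flask holds 0.022 M of starting material against 6.60 mM of protic impurity, so the impurity is the smaller charge, and these two amounts are the ones to compare.

| setting | zeta | flask |
|---|---|---|
| starting material | 0.044 M | 0.022 M |
| protic impurity | 6.6 mM | 6.60 mM |
| remark | run made earlier |  |
| time |  | 6.0 h |

zeta run (percent of the starting material charged)

| time / min | isomer of the product A / % | target / % | starting material / % |
|---|---|---|---|
| 4.00 | 0.5 | 6.0 | 70.1 |
| 12.0 | 2.4 | 18.0 | 40.6 |
| 20.0 | 4.1 | 23.7 | 26.0 |
| 30.0 | 7.5 | 24.3 | 14.5 |
| 40.0 | 9.9 | 26.6 | 8.4 |
| 60.0 | 15.2 | 25.4 | 4.6 |
| 80.0 | 21.8 | 24.7 | 1.1 |

(readings scatter by 1 percentage point)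

- a reading or a percentage of target counts all its forms, free or not

- ratio of isomer of the product A to target at 80 s
- ratio of isomer of the product A to target at 20 min
- ratio of isomer of the product A to target at 6.0 h
- which of isomer of the product A and target there is more of at 6.0 h

My reckoning assumes that each impurity molecule destroys one molecule of starting material. The balance of the impurity then gives q = 30.0% for this flask, the quench ceiling: the impurity charge over the starting material charge, the largest share of the charge the impurity can take. As the limiting reagent of that loss, it leaves at least 70.0% of the charge for everything else. In the zeta run q was 15.0%. A loss taken from the starting material should cut target and isomer of the product A by the same factor, so I expect this flask's ratios to follow the zeta readings at equal times. Those readings give 0.173 at 20.0 min and 0.883 at 80.0 min, with the isomer still climbing, so I expect the isomer to lead at 6.0 h.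

The forecast, reasoning that “The flask has the same impurity concentration but half the substrate”, gave 0.03, 0.22 and 2.4 at 80 s, 20 min and 6.0 h, with isomer of the product A ahead.

The flask gives 0.0562, 0.223 and 6.26, with isomer of the product A ahead, 51.9% against 8.28% of target.

    starting material → intermediate (k = 0.0578 min⁻¹)
    intermediate ⇌ target (K = 1.80, k = 0.420 min⁻¹)
    intermediate ⇌ isomer of the product A (K = 30.3, k = 0.0198 min⁻¹)
    crystals ⇌ target, rate k4*(cs4 - [target]) while solid is left; crystals form when [target] > cs4 (solubility = 16.0 mM, k = 4.27 min⁻¹)
    starting material + protic impurity → quenched substrate (k = 8.72 M⁻¹ min⁻¹)
    target ⇌ isomer of the product B (K = 0.956, k = 0.170 min⁻¹)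

At 6.00 h this flask holds 27.3% of quenched substrate, below q, and 9.0% of the impurity's own charge remains. The neighbouring flask, the same but charged with 0.026 M of impurity, has q = 118%, so the impurity is now the larger charge, and q, standing above the whole charge, is no ceiling there. At 6.00 h that neighbouring flask has 0% of its starting material left, the first charge to run out, while 71.8% of that charge stands as quenched substrate and 39% of the impurity's own charge remains. Its ratio of isomer of the product A to target is 6.48, from 20.3% of isomer of the product A against 3.13% of target.

The earlier runs and the new flask stem from a simulated flask for an exercise; scatter was added.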